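I had 4 questions to answer about this flask, and one level of dissolved target served them.

starting material 0.10 M; salt in the second phase 1.20 equiv; spent carrier 8.3 mol%; time 20 s; volume of the second phase over the first 0.25
- how much target and crystals together there is at 20 s, in percent of the starting material charged
- concentration of target in solution at 10 s, in percent of saturation
- the change that raises the amount of target and crystals together at 20 s, in percent of the starting material charged most ("none" if none brings more than 2 percentage points) (ash / elm / oak / none)
- amount of target and crystals together at 20 s, in percent of the starting material charged, after oak
- target is meant together with its crystals
- in the second phase: salt in the second phase, spent salt in the second phase; everything else is in the first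
- charges count per volume of the first phase; a concentration in a rate is the amount of a species over the volume of its own phase; every rate counts per litre of the first phase
- solid, in amounts per volume of the solution: crystals
- run time (flask): 20 s
    spent carrier + salt in the second phase ⇌ fresh carrier + spent salt in the second phase (K1 = 18, k1 = 3.4 /M/s)
    starting material + fresh carrier ⇌ target + spent carrier (K2 = 18, k2 = 7.3 /M/s)
    crystals ⇌ target, rate k3*(cs3 - [target]) while solid is left; crystals form when [target] > cs3 (cs3 = 1.1 mM, k3 = 0.37 /s)
    target + fresh carrier → over-reaction product + fresh carrier (k4 = 40 /M/s)

Fresh carrier turns starting material into target and becomes spent carrier, and the salt in the second phase refreshes it. Dissolved target then leaves solution by two exits: into crystals above the solubility or, through fresh carrier again, into over-reaction product. I began with the carrier: the salt stood at 0.480 M in its own phase, and balancing the forward steps made 69.1 % of the carrier fresh, which is 5.73 mM.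

I then set up a small table with one row per exit and two columns, coefficient and base. Crystals had 0.37 /s acting on the excess of c(target) over 1.1 mM, and over-reaction product had 0.229 /s acting on c(target) whole. The first column favoured crystals, but the second favoured over-reaction product, so the rows met at a crossing level, the c(target) at which both exits run equally fast, 2.89 mM; above it crystals take more.

I reckoned 56.7 % of the starting material turned over by 20 s, and setting making equal to leaving gave me a level of 5.27 mM at 10 s, or 479 % of saturation, which is above the crossing. At that level my reckoning gave crystals 56.1 % of what left solution, so I committed to about 31.8 %, leaving aside what was still dissolved. Ash lowered the crossing to 1.59 mM and oak raised it to 5.78 mM, giving about 28.6 %, so I chose ash.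

The forecast gave 30 %, 520 %, ash and 27 %, saying that faster crystallisation “protects target best”.

The simulation gave 32.9 %, 514 %, ash and 30.2 %, with ash at 6.5 percentage points, elm at 1.5 points and oak at −2.7 points.

In this flask at 10.0 s, dissolved target read 5.65 mM, so crystals were forming at 1.68 mM/s and over-reaction product at 1.28 mM/s. Crystals by then held 15.3 % against 11.6 % of over-reaction product.

For the neighbour flask, with 0.025 M of starting material and the same equivalents and loading, my reckoning kept the fresh share at 69.1 % and put fresh carrier at 1.43 mM and the crossing at 1.30 mM, with a level at 20 s of 1.45 mM, just above it, so I reckoned about 11.5 %. That flask gave 12.2 %, with crystals at 6.37 % against 4.92 % of over-reaction product.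

The constants used here stand for no real mixture; the run is a simulation.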